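**Strategy.** The route rests on disconnecting the butenolide and the ten-membered carbocycle together at C5–C6, C6–C7, C11–C12 and C12–O: both carbonyl-level carbons C6 and C12, which flank the C7=C11 alkene, come from carbon monoxide. One palladium/light cascade on an acyclic neopentyl iodide (C5 on quaternary C4 of the dihydrofuran ring, hence no β-hydrogen) bearing a silylated butynediol-type alkyne should form the carbocycle (nine-membered oxacycle) and the ylidene butenolide at once. The precursor holds only the dihydrofuran ring and the three stereocentres C4, C8 and C10, drawn from (S)-2-methylglycidol, catalyst-controlled ynone reduction and (S)-citramalic acid; its C10 hydroxyl is masked as a silyl ether.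

Key step: step 13

Remark: atom labels C1–C13 are those of the target skeleton (carbocycle C1–C10, oxygen bridge C1–O–C4, lactone carbonyl C12, acetoxymethyl C13); 1, 3, 8 and 10 are taken as commercial; the epimer mixtures at the sulfonyl carbon of 14 and at the ketal carbon of 16–19 are erased later.

**Step 1**
Reactants: 1 (S)-citramalic acid
Product: 2 2-[(4S)-2,2,4-trimethyl-5-oxo-1,3-dioxolan-4-yl]acetic acid
Conditions: Me2C(OMe)2, TsOH·H2O (cat.), acetone, 23 °C
Reagents that add atoms: 2,2-dimethoxypropane, COC(C)(C)OC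
Why: Acid-catalysed acetalization in which only the α-hydroxy acid can form the five-membered 1,3-dioxolan-4-one, so one operation masks C10–OH, activates the C1 carboxyl and leaves the C8 carboxyl free without touching the quaternary centre.

**Step 2**
Reactants: 2 dioxolanone acid; 3 tert-butyldimethyl(prop-2-yn-1-yloxy)silane
Product: 5 ynone (5S)-5-{5-[(tert-butyldimethylsilyl)oxy]-2-oxopent-3-yn-1-yl}-2,2,5-trimethyl-1,3-dioxolan-4-one, via acid chloride 4 (not isolated)
Conditions: (COCl)2, DMF (cat.), CH2Cl2, 0 → 23 °C, evaporate; then 3, PdCl2(PPh3)2 (2 mol%), CuI (4 mol%), Et3N (1.2 equiv), THF, 23 °C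
Reagents that add atoms: oxalyl chloride (supplies only the chlorine of 4), O=C(Cl)C(Cl)=O
Why: Acyl Sonogashira coupling of the acid chloride with the terminal alkyne forms the C7–C8 bond at the ketone oxidation level without touching the dioxolanone, and only a slight excess of amine is used so that the β-oxygen is not eliminated.

**Step 3**
Reactants: 5 ynone
Product: 6 (5S)-5-{(2R)-5-[(tert-butyldimethylsilyl)oxy]-2-hydroxypent-3-yn-1-yl}-2,2,5-trimethyl-1,3-dioxolan-4-one
Conditions: Ru[(R,R)-TsDPEN](p-cymene) (1 mol%), i-PrOH, 23 °C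
Reagents that add atoms: none
Why: Noyori asymmetric transfer hydrogenation of the ynone, in which the (R,R)-configured catalyst delivers hydride to one carbonyl face and so sets C8 as R under catalyst control (alkynyl versus alkyl differentiation), independently of the remote C10 centre.

**Step 4**
Reactants: 6 propargylic alcohol
Product: 7 (5S)-5-{(2R)-2,5-bis[(tert-butyldimethylsilyl)oxy]pent-3-yn-1-yl}-2,2,5-trimethyl-1,3-dioxolan-4-one
Conditions: TBSOTf, 2,6-lutidine, CH2Cl2, −78 → 0 °C
Reagents that add atoms: tert-butyldimethylsilyl triflate, CC(C)(C)[Si](C)(C)OS(=O)(=O)C(F)(F)F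
Why: Silyl triflate silylation of the secondary propargylic alcohol, fast at low temperature so that the alcohol is capped before it can translactonize onto the dioxolanone.

**Step 5**
Reactants: 8 (S)-2-methylglycidol
Product: 9 (2R)-2-{[(4-methoxybenzyl)oxy]methyl}-2-methyloxirane
Conditions: NaH, PMBCl, Bu4NI (cat.), THF/DMF, 0 → 23 °C
Reagents that add atoms: 4-methoxybenzyl chloride, COc1ccc(CCl)cc1
Why: Williamson etherification, in which the alkoxide can only undergo a degenerate Payne rearrangement that returns the same enantiomer, so the C4 centre is carried over unchanged (its descriptor becomes R by priority change only).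

**Step 6**
Reactants: 9 PMB-protected epoxide; 10 methyl phenyl sulfone
Product: 12 (2R)-1-[(4-methoxybenzyl)oxy]-2-methyl-4-(phenylsulfonyl)butan-2-ol, via lithiated sulfone 11 (not isolated)
Conditions: 10, n-BuLi, THF, −78 °C; then 9, DMPU, −78 → 23 °C; H2O
Reagents that add atoms: n-butyllithium (supplies only the lithium of 11), [Li]CCCC
Why: SN2 opening of the epoxide at its unsubstituted CH2 terminus by the α-sulfonyl carbanion makes the C2–C3 bond and leaves the quaternary C4 centre untouched, now as the tertiary alcohol that will become the ring oxygen.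

**Step 7**
Reactants: 12 hydroxy sulfone (3 equiv); 7 silylated dioxolanone
Product: 14 β-keto sulfone (2R,6S,8R)-8,11-bis[(tert-butyldimethylsilyl)oxy]-2,6-dihydroxy-1-[(4-methoxybenzyl)oxy]-2,6-dimethyl-4-(phenylsulfonyl)undec-9-yn-5-one, via dilithio sulfone 13 (not isolated)
Conditions: 12, n-BuLi (2 equiv per 12), THF, −78 → −20 °C; then 7, −78 → 0 °C; AcOH quench
Reagents that add atoms: n-butyllithium (supplies only the lithium of 13), [Li]CCCC
Why: Claisen-type C-acylation of the sulfone carbanion by the activated, non-enolizable dioxolanone carbonyl forms C1–C2, and collapse of the tetrahedral adduct with loss of acetone frees the C10 carbinol, while the excess dianion takes up the acidic β-keto sulfone and the acetone (the C2 epimers are inconsequential).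

**Step 8**
Reactants: 14 β-keto sulfone
Product: 15 (2R,6S,8R)-8,11-bis[(tert-butyldimethylsilyl)oxy]-2,6-dihydroxy-1-[(4-methoxybenzyl)oxy]-2,6-dimethylundec-9-yn-5-one
Conditions: SmI2 (2.5 equiv), THF/MeOH, −78 °C
Reagents that add atoms: none
Why: Reductive desulfonylation of the β-keto sulfone by single-electron transfer (ketyl, loss of sulfinate, samarium enolate, protonation), which is much faster than reduction of the α-hydroxy ketone, the alkyne or the ethers.

**Step 9**
Reactants: 15 γ-hydroxy ketone
Product: 16 methyl ketal (2S,4R)-4,7-bis[(tert-butyldimethylsilyl)oxy]-2-[(5R)-2-methoxy-5-{[(4-methoxybenzyl)oxy]methyl}-5-methyloxolan-2-yl]hept-5-yn-2-ol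
Conditions: PPTS (cat.), HC(OMe)3, MeOH, 0 °C
Reagents that add atoms: methanol, CO
Why: Acid-catalysed ketalization in which the γ-hydroxy ketone closes to the five-membered hemiketal (C4–O–C1) and is trapped by methanol as the mixed methyl ketal, a stored form of the enol ether that tolerates the oxidant and the iodination to come, while the blocked C5 and C8 oxygens cannot form bicyclic or spiro ketals.

**Step 10**
Reactants: 16 methyl ketal
Product: 17 (2S,4R)-4,7-bis[(tert-butyldimethylsilyl)oxy]-2-[(5R)-5-(hydroxymethyl)-2-methoxy-5-methyloxolan-2-yl]hept-5-yn-2-ol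
Conditions: DDQ, CH2Cl2/pH 7 buffer, 0 °C
Reagents that add atoms: none
Why: Oxidative cleavage of the 4-methoxybenzyl ether by DDQ (benzylic hydride abstraction and hydrolysis) frees the C5 alcohol while silyl ethers, alkyne and the buffered ketal are untouched, and no electron-rich enol ether is present at this stage.

**Step 11**
Reactants: 17 primary alcohol
Product: 18 (2S,4R)-4,7-bis[(tert-butyldimethylsilyl)oxy]-2-[(5R)-5-(iodomethyl)-2-methoxy-5-methyloxolan-2-yl]hept-5-yn-2-ol
Conditions: PPh3, I2, imidazole, toluene, 70 °C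
Reagents that add atoms: iodine, II
Why: Appel iodination, in which the alkoxyphosphonium of the primary neopentyl-type alcohol is displaced by iodide on warming and the hindered tertiary C10 alcohol does not compete.

**Step 12**
Reactants: 18 iodide
Product: 20 (5R)-2-{(2S,4R)-4,7-bis[(tert-butyldimethylsilyl)oxy]-2-[(triethylsilyl)oxy]hept-5-yn-2-yl}-5-(iodomethyl)-5-methyl-4,5-dihydrofuran, via silylated ketal 19 (not isolated)
Conditions: TESOTf (3 equiv), i-Pr2NEt (4 equiv), CH2Cl2, −78 → 0 °C
Reagents that add atoms: triethylsilyl triflate, CC[Si](CC)(CC)OS(=O)(=O)C(F)(F)F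
Why: The silyl triflate first silylates the tertiary C10 alcohol and then ionizes the methyl ketal to the cyclic oxocarbenium ion, which the amine deprotonates at C2 (C10 carries no hydrogen), a silyl triflate/amine ketal-to-enol-ether elimination that releases the acid-sensitive dihydrofuran only now and under basic conditions.

**Step 13**
Reactants: 20 iodo alkyne precursor; 21 carbon monoxide (two molecules incorporated)
Product: 22 (4R,5E,8R,10S)-8,13-bis[(tert-butyldimethylsilyl)oxy]-10-[(triethylsilyl)oxy]-1,4-epoxygermacra-1,5,7(11)-trien-12,6-olide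
Conditions: Pd(PPh3)4 (20 mol%), CO (40 atm), i-Pr2NEt (3 equiv), PhH/MeCN (4:1), 0.002 M, hν (Xe lamp, Pyrex), 40 °C
Reagents that add atoms: carbon monoxide (compound 21), [C-]#[O+]
Why: Proposed new method: photoexcited zerovalent palladium reduces the C5–I bond to the neopentyl C5 radical, which under CO pressure is carbonylated faster than it can fragment and recombines with monovalent palladium to the C6 acylpalladium (C4 is quaternary, so no β-hydride path); intramolecular syn acylpalladation of the alkyne bonds C6 to C7, a second CO inserts at the C11 vinylpalladium, and the enol oxygen of the C6 ketone (enolizable only toward C5) is acylated at C12, releasing the butenolide and zerovalent palladium. The closest known chemistry is the palladium/light carbonylation of alkyl iodides and the cyclic acylpalladation of alkynes ended by carbonylative enol lactonization, so far limited to five- and six-membered rings. The carbocycle closes 10-exo-dig (9-exo-dig when counted through the ring oxygen) and the butenolide 5-exo-trig by O-acylation. No stereocentre is formed; syn addition fixes C6 and C12 cis on C7=C11, and the nine-membered oxacycle can hold only the C5=C6 isomer with C4 cis to C7. The step needs exo attack at C7 (ten- rather than eleven-membered ring) and no interception of either acylpalladium before cyclization; this is meant to be secured by the tether length, high dilution, the absence of any free hydroxyl (as a triethylsilyl ether, C10–O can neither lactonize onto C6 nor add to the alkyne) and silyl rather than acyl groups on the propargylic oxygens (no ionization, no β-acyloxy elimination).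

**Step 14**
Reactants: 22 tris-silyl ether
Product: 23 (4R,5E,8R,10S)-8,10,13-trihydroxy-1,4-epoxygermacra-1,5,7(11)-trien-12,6-olide
Conditions: TBAF, AcOH (1:1), THF, 0 → 23 °C
Reagents that add atoms: none
Why: Fluoride-mediated cleavage of the three silyl ethers, buffered with acetic acid so that neither the enol ether nor the enol lactone is exposed to strong acid or base.

**Step 15**
Reactants: 23 triol
Product: 24 (4R,5E,8R,10S)-13-acetoxy-8,10-dihydroxy-1,4-epoxygermacra-1,5,7(11)-trien-12,6-olide
Conditions: AcCl, 2,4,6-collidine, CH2Cl2, −78 °C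
Reagents that add atoms: acetyl chloride, CC(Cl)=O
Why: Rate-controlled acylation with acetyl chloride and a hindered pyridine base at low temperature selects the primary allylic C13 hydroxyl over the secondary C8 and tertiary C10 hydroxyls.

**Step 16**
Reactants: 24 monoacetate
Product: 25 target, (4R,5E,8R,10S)-13-acetoxy-10-hydroxy-8-(methacryloyloxy)-1,4-epoxygermacra-1,5,7(11)-trien-12,6-olide
Conditions: methacrylic anhydride, Et3N, DMAP (cat.), CH2Cl2, 0 °C
Reagents that add atoms: methacrylic anhydride, C=C(C)C(=O)OC(=O)C(C)=C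
Why: Nucleophilic-catalysed (DMAP) acylation of the secondary C8 alcohol by the anhydride (Steglich-type esterification), under which the tertiary C10 alcohol stays free.

**Compound list**

1 | (S)-citramalic acid | OC(=O)C[C@](C)(O)C(=O)O | starting material
2 | 2-[(4S)-2,2,4-trimethyl-5-oxo-1,3-dioxolan-4-yl]acetic acid | OC(=O)C[C@]1(C)OC(C)(C)OC1=O | intermediate
3 | tert-butyldimethyl(prop-2-yn-1-yloxy)silane | C#CCO[Si](C)(C)C(C)(C)C | starting material
4 | 2-[(4S)-2,2,4-trimethyl-5-oxo-1,3-dioxolan-4-yl]acetyl chloride (not isolated) | ClC(=O)C[C@]1(C)OC(C)(C)OC1=O | intermediate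
5 | (5S)-5-{5-[(tert-butyldimethylsilyl)oxy]-2-oxopent-3-yn-1-yl}-2,2,5-trimethyl-1,3-dioxolan-4-one | CC(C)(C)[Si](C)(C)OCC#CC(=O)C[C@]1(C)OC(C)(C)OC1=O | intermediate
6 | (5S)-5-{(2R)-5-[(tert-butyldimethylsilyl)oxy]-2-hydroxypent-3-yn-1-yl}-2,2,5-trimethyl-1,3-dioxolan-4-one | CC(C)(C)[Si](C)(C)OCC#C[C@H](O)C[C@]1(C)OC(C)(C)OC1=O | intermediate
7 | (5S)-5-{(2R)-2,5-bis[(tert-butyldimethylsilyl)oxy]pent-3-yn-1-yl}-2,2,5-trimethyl-1,3-dioxolan-4-one | CC(C)(C)[Si](C)(C)OCC#C[C@H](O[Si](C)(C)C(C)(C)C)C[C@]1(C)OC(C)(C)OC1=O | intermediate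
8 | (S)-2-methylglycidol | OC[C@@]1(C)CO1 | starting material
9 | (2R)-2-{[(4-methoxybenzyl)oxy]methyl}-2-methyloxirane | COc1ccc(COC[C@@]2(C)CO2)cc1 | intermediate
10 | methyl phenyl sulfone | CS(=O)(=O)c1ccccc1 | starting material
11 | [(phenylsulfonyl)methyl]lithium (not isolated) | [Li]CS(=O)(=O)c1ccccc1 | intermediate
12 | (2R)-1-[(4-methoxybenzyl)oxy]-2-methyl-4-(phenylsulfonyl)butan-2-ol | COc1ccc(COC[C@](C)(O)CCS(=O)(=O)c2ccccc2)cc1 | intermediate
13 | O,C4-dilithio derivative of 12 (not isolated) | COc1ccc(COC[C@](C)(O[Li])CC([Li])S(=O)(=O)c2ccccc2)cc1 | intermediate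
14 | (2R,6S,8R)-8,11-bis[(tert-butyldimethylsilyl)oxy]-2,6-dihydroxy-1-[(4-methoxybenzyl)oxy]-2,6-dimethyl-4-(phenylsulfonyl)undec-9-yn-5-one (epimers at C4 of the chain) | COc1ccc(COC[C@](C)(O)CC(S(=O)(=O)c2ccccc2)C(=O)[C@@](C)(O)C[C@@H](O[Si](C)(C)C(C)(C)C)C#CCO[Si](C)(C)C(C)(C)C)cc1 | intermediate
15 | (2R,6S,8R)-8,11-bis[(tert-butyldimethylsilyl)oxy]-2,6-dihydroxy-1-[(4-methoxybenzyl)oxy]-2,6-dimethylundec-9-yn-5-one | COc1ccc(COC[C@](C)(O)CCC(=O)[C@@](C)(O)C[C@@H](O[Si](C)(C)C(C)(C)C)C#CCO[Si](C)(C)C(C)(C)C)cc1 | intermediate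
16 | (2S,4R)-4,7-bis[(tert-butyldimethylsilyl)oxy]-2-[(5R)-2-methoxy-5-{[(4-methoxybenzyl)oxy]methyl}-5-methyloxolan-2-yl]hept-5-yn-2-ol (epimers at the ketal carbon) | COc1ccc(COC[C@@]2(C)CCC(OC)(O2)[C@@](C)(O)C[C@@H](O[Si](C)(C)C(C)(C)C)C#CCO[Si](C)(C)C(C)(C)C)cc1 | intermediate
17 | (2S,4R)-4,7-bis[(tert-butyldimethylsilyl)oxy]-2-[(5R)-5-(hydroxymethyl)-2-methoxy-5-methyloxolan-2-yl]hept-5-yn-2-ol | OC[C@@]1(C)CCC(OC)(O1)[C@@](C)(O)C[C@@H](O[Si](C)(C)C(C)(C)C)C#CCO[Si](C)(C)C(C)(C)C | intermediate
18 | (2S,4R)-4,7-bis[(tert-butyldimethylsilyl)oxy]-2-[(5R)-5-(iodomethyl)-2-methoxy-5-methyloxolan-2-yl]hept-5-yn-2-ol | IC[C@@]1(C)CCC(OC)(O1)[C@@](C)(O)C[C@@H](O[Si](C)(C)C(C)(C)C)C#CCO[Si](C)(C)C(C)(C)C | intermediate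
19 | triethylsilyl ether of 18 at the tertiary C10 hydroxyl (not isolated) | IC[C@@]1(C)CCC(OC)(O1)[C@@](C)(O[Si](CC)(CC)CC)C[C@@H](O[Si](C)(C)C(C)(C)C)C#CCO[Si](C)(C)C(C)(C)C | intermediate
20 | (5R)-2-{(2S,4R)-4,7-bis[(tert-butyldimethylsilyl)oxy]-2-[(triethylsilyl)oxy]hept-5-yn-2-yl}-5-(iodomethyl)-5-methyl-4,5-dihydrofuran | CC(C)(C)[Si](C)(C)O[C@H](C[C@](C)(O[Si](CC)(CC)CC)C1=CC[C@](C)(CI)O1)C#CCO[Si](C)(C)C(C)(C)C | intermediate
21 | carbon monoxide | [C-]#[O+] | starting material
22 | (4R,5E,8R,10S)-8,13-bis[(tert-butyldimethylsilyl)oxy]-10-[(triethylsilyl)oxy]-1,4-epoxygermacra-1,5,7(11)-trien-12,6-olide | CC(C)(C)[Si](C)(C)O[C@@H]1C[C@](C)(O[Si](CC)(CC)CC)C2=CC[C@](C)(/C=C3/OC(=O)C(CO[Si](C)(C)C(C)(C)C)=C31)O2 | intermediate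
23 | (4R,5E,8R,10S)-8,10,13-trihydroxy-1,4-epoxygermacra-1,5,7(11)-trien-12,6-olide | O[C@@H]1C[C@](C)(O)C2=CC[C@](C)(/C=C3/OC(=O)C(CO)=C31)O2 | intermediate
24 | (4R,5E,8R,10S)-13-acetoxy-8,10-dihydroxy-1,4-epoxygermacra-1,5,7(11)-trien-12,6-olide | O[C@@H]1C[C@](C)(O)C2=CC[C@](C)(/C=C3/OC(=O)C(COC(C)=O)=C31)O2 | intermediate
25 | (4R,5E,8R,10S)-13-acetoxy-10-hydroxy-8-(methacryloyloxy)-1,4-epoxygermacra-1,5,7(11)-trien-12,6-olide (CNP0394509.1) | C=C(C)C(=O)O[C@@H]1C[C@](C)(O)C2=CC[C@](C)(/C=C3/OC(=O)C(COC(C)=O)=C31)O2 | target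

**Totals.** Total steps: 16. Longest linear sequence: 14 steps (from 1 through steps 1–4 and 7–16).

**Steps most likely to fail**

1. Step 13 (the new reaction). What may go wrong: intermolecular capture or reduction of the C6 acylpalladium and fragmentation of the C5 radical (β-scission of the C4–O bond) may outrun the ten-membered acylpalladation, or the alkyne may insert with the wrong regiochemistry. The fallback uses known reactions and makes the carbocycle by ring expansion instead of direct macrocyclization; it sets out from iodide 18 and comes back at 22. Palladium/light carbonylation of 18 without added alcohol (Pd(PPh3)4, CO, K2CO3, hν) should let the free C10 hydroxyl trap the acyl group as the bridged seven-membered lactone F1; only the ketal epimer with C10 cis to C5 can close, and the other would be recycled through acidic methanol. The alkyne–titanium complex generated with Ti(O-i-Pr)4 and i-PrMgCl (2 equiv) should attack this lactone carbonyl through a six-membered transition state (intramolecular nucleophilic acyl substitution). This moves the C6 acyl from O10 to C7, opens the lactone to the ten-membered ketone and leaves titanium on C11 cis to C6; iodine should then give the macrocyclic (Z)-β-iodo enone F2. Carbonylative enol lactonization of the β-iodo enone (PdCl2(PPh3)2, CO, Et3N; a five-membered closure) should give the ylidene butenolide ketal F3, and the conditions of step 12 (TESOTf, i-Pr2NEt) should turn F3 into 22.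

2. Step 7. What may go wrong: attack of the hindered secondary sulfonyl carbanion on the carbonyl next to quaternary C10 may be slow, so that proton transfer from released acetone or from the product stops the acylation early. The fallback replaces acylation by addition to an aldehyde and re-oxidation; it sets out from 7 and comes back at 14. i-Bu2AlH (CH2Cl2, −78 °C) should reduce the dioxolanone to the dioxolanol F4, a masked α-hydroxy aldehyde; excess dianion 13 should add to it with loss of acetone to give the β-hydroxy sulfone F5; Dess–Martin oxidation of its only secondary alcohol should give 14.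

3. Step 12. What may go wrong: ionization of the ketal next to the silylated C10 may be slow, or may take the ring-opening path (cleavage of the ring C–O bond to an acyclic methyl enol ether) or a 1,2-shift from C10. The fallback replaces Lewis-acid ionization by base-mediated elimination of an anomeric sulfonate; it sets out from 18 and comes back at 20. TESOTf/2,6-lutidine at −78 °C should give the silylated ketal 19 (isolated here), PPTS in wet acetone should hydrolyse it to the hemiketal F6, and MsCl/Et3N should convert F6 through the anomeric mesylate F7 (not isolated) into 20.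

**Further compounds**

F1 | step 13 | bridged seven-membered lactone (C6 acyl on O10, methyl ketal retained) | O=C1C[C@@]2(C)CC[C@](OC)(O2)[C@@](C)(O1)C[C@@H](O[Si](C)(C)C(C)(C)C)C#CCO[Si](C)(C)C(C)(C)C
F2 | step 13 | macrocyclic (Z)-β-iodo enone (C6 ketone, C11 iodide, free C10 hydroxyl, methyl ketal) | O=C1C[C@@]2(C)CC[C@](OC)(O2)[C@@](C)(O)C[C@@H](O[Si](C)(C)C(C)(C)C)/C1=C(/I)CO[Si](C)(C)C(C)(C)C
F3 | step 13 | ylidene butenolide methyl ketal (free C10 hydroxyl, 8,13-bis-silyl ether) | CC(C)(C)[Si](C)(C)O[C@@H]1C[C@](C)(O)[C@]2(OC)CC[C@](C)(/C=C3/OC(=O)C(CO[Si](C)(C)C(C)(C)C)=C31)O2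
F4 | step 7 | (5S)-5-{(2R)-2,5-bis[(tert-butyldimethylsilyl)oxy]pent-3-yn-1-yl}-2,2,5-trimethyl-1,3-dioxolan-4-ol | CC(C)(C)[Si](C)(C)OCC#C[C@H](O[Si](C)(C)C(C)(C)C)C[C@]1(C)OC(C)(C)OC1O
F5 | step 7 | β-hydroxy sulfone (C1 carbinol analogue of 14) | COc1ccc(COC[C@](C)(O)CC(S(=O)(=O)c2ccccc2)C(O)[C@@](C)(O)C[C@@H](O[Si](C)(C)C(C)(C)C)C#CCO[Si](C)(C)C(C)(C)C)cc1
F6 | step 12 | hemiketal of 19 (hydroxyl in place of methoxyl at C1) | IC[C@@]1(C)CCC(O)(O1)[C@@](C)(O[Si](CC)(CC)CC)C[C@@H](O[Si](C)(C)C(C)(C)C)C#CCO[Si](C)(C)C(C)(C)C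
F7 | step 12 | anomeric mesylate of F6 (not isolated) | IC[C@@]1(C)CCC(OS(C)(=O)=O)(O1)[C@@](C)(O[Si](CC)(CC)CC)C[C@@H](O[Si](C)(C)C(C)(C)C)C#CCO[Si](C)(C)C(C)(C)C
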